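The route rests on cutting the 2,3-dihydrobenzofuran (ring E, fused to ring D) at O1–C7a and C2–C3: C2 and O1 come from the C=O of a trimeric aryl aldehyde, C3–C3a–C7a from an (o-triflyloxyaryl)acetyl imide made from 5-iodovanillin. The key step unites both halves in one flask: an auxiliary-controlled boron syn-aldol forms C2–C3 and sets both stereocentres, then palladium-catalysed O-arylation of the aldolate closes ring E. It exploits the fact that C7a of ring D is a phenol-derived carbon ortho to the benzylic C3, and that C2 is a benzylic carbinol carbon. The two erythro arylglycerol β-aryl ether units are built beforehand by iterative anti-glycolate aldol reactions.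

Key step: step 16

Labels: ring A = guaiacyl ring; rings B and C = the two syringyl rings; ring D = benzo ring and ring E = oxygen ring of the 2,3-dihydrobenzofuran, with positions O1, C2, C3, C3a, C7a. ArB = aryl residue of aldehyde 11 (11 without CHO); ArC = aryl residue of aldehyde 17 (17 without CHO).
Assumption: the MgCl2-catalysed anti-aldol is taken to keep its usual stereochemical course (chelated Z-enolate, attack anti to the benzyl group, anti adduct) with the aryloxyacetyl imide 5.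

Step 1
Reactants: 1 vanillin
Product: 2 3-methoxy-4-(methoxymethoxy)benzaldehyde
Conditions: MeOCH2Cl, i-Pr2NEt, CH2Cl2, 0 °C → rt
Reagents that add atoms: chloromethyl methyl ether, COCCl
Why: Williamson-type O-alkylation of the phenol should give a MOM ether that survives the later organolithium, hydride and Lewis-acid steps and falls off with acid at the end.

Step 2
Reactants: 3 4-bromo-2,6-dimethoxyphenol; 4 (4S)-4-benzyl-3-(chloroacetyl)-1,3-oxazolidin-2-one
Product: 5 (4S)-4-benzyl-3-[(4-bromo-2,6-dimethoxyphenoxy)acetyl]-1,3-oxazolidin-2-one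
Conditions: K2CO3, NaI (10 mol%), MeCN, rt
Reagents that add atoms: none
Why: Williamson displacement of the activated α-chloro imide by the phenoxide (iodide catalysis) should give the aryloxyacetyl imide without touching the auxiliary stereocentre.

Step 3
Reactants: 2 3-methoxy-4-(methoxymethoxy)benzaldehyde; 5 glycolate imide
Product: 6 (4S)-4-benzyl-3-{(2R,3R)-2-(4-bromo-2,6-dimethoxyphenoxy)-3-[3-methoxy-4-(methoxymethoxy)phenyl]-3-(trimethylsilyloxy)propanoyl}-1,3-oxazolidin-2-one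
Conditions: MgCl2 (20 mol%), Et3N, TMSCl, EtOAc, rt
Reagents that add atoms: chlorotrimethylsilane, C[Si](C)(C)Cl
Why: In this MgCl2-catalysed direct anti-aldol of an N-acyl oxazolidinone with an aromatic aldehyde (Evans anti-aldol with silyl turnover) the chelated (Z)-magnesium enolate should be attacked on the face opposite the benzyl group, which sets C2 of the new chain as R, and the boat-like transition state should give the anti (3R) silyl ether, which is the erythro relationship of the target.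

Step 4
Reactants: 6 anti-aldol silyl ether
Product: 8 (1R,2S)-2-(4-bromo-2,6-dimethoxyphenoxy)-1-[3-methoxy-4-(methoxymethoxy)phenyl]propane-1,3-diol, via TMS-protected alcohol 7 (not isolated)
Conditions: LiBH4, H2O (1 equiv), THF, 0 °C; then K2CO3 (cat.), MeOH, rt
Reagents that add atoms: none
Why: Hydride should attack the exocyclic imide carbonyl (reductive removal of the oxazolidinone auxiliary) and base-catalysed methanolysis then frees the secondary alcohol, with no change at either stereocentre.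

Step 5
Reactants: 8 erythro diol
Product: 9 (4R,5S)-5-(4-bromo-2,6-dimethoxyphenoxy)-4-[3-methoxy-4-(methoxymethoxy)phenyl]-2,2-dimethyl-1,3-dioxane
Conditions: 2,2-dimethoxypropane, PPTS (cat.), acetone, rt
Reagents that add atoms: 2,2-dimethoxypropane, COC(C)(C)OC
Why: Acid-catalysed transacetalisation should close the six-membered acetonide over the 1,3-diol and so mask both hydroxyls for the organolithium step.

Step 6
Reactants: 9 acetonide aryl bromide
Product: 11 3,5-dimethoxy-4-({(4R,5S)-4-[3-methoxy-4-(methoxymethoxy)phenyl]-2,2-dimethyl-1,3-dioxan-5-yl}oxy)benzaldehyde, via aryllithium 10 (not isolated)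
Conditions: n-BuLi, THF, −78 °C; DMF; aq. NH4Cl
Reagents that add atoms: N,N-dimethylformamide, CN(C)C=O
Why: Bromine–lithium exchange should outrun any deprotonation at −78 °C and the aryllithium is formylated by DMF (Bouveault aldehyde synthesis).

Step 7
Reactants: 11 dimer aldehyde; 5 glycolate imide
Product: 12 (4S)-4-benzyl-3-[(2R,3R)-3-ArB-2-(4-bromo-2,6-dimethoxyphenoxy)-3-(trimethylsilyloxy)propanoyl]-1,3-oxazolidin-2-one
Conditions: MgCl2 (20 mol%), Et3N, TMSCl, EtOAc, rt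
Reagents that add atoms: chlorotrimethylsilane, C[Si](C)(C)Cl
Why: The same MgCl2-catalysed Evans anti-aldol should again set C2 (R) by attack anti to the benzyl group of the chelated (Z)-enolate and C3 (R) by the anti-selective boat transition state, the remote acetonide having no say.

Step 8
Reactants: 12 anti-aldol silyl ether
Product: 14 (1R,2S)-1-ArB-2-(4-bromo-2,6-dimethoxyphenoxy)propane-1,3-diol, via TMS-protected alcohol 13 (not isolated)
Conditions: LiBH4, H2O (1 equiv), THF, 0 °C; then K2CO3 (cat.), MeOH, rt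
Reagents that add atoms: none
Why: Reductive removal of the oxazolidinone auxiliary by hydride and mild methanolysis of the silyl ether should leave the first acetonide, the MOM ether and all four stereocentres untouched.

Step 9
Reactants: 14 erythro diol
Product: 15 (4R,5S)-4-ArB-5-(4-bromo-2,6-dimethoxyphenoxy)-2,2-dimethyl-1,3-dioxane
Conditions: 2,2-dimethoxypropane, PPTS (cat.), acetone, rt
Reagents that add atoms: 2,2-dimethoxypropane, COC(C)(C)OC
Why: Acid-catalysed transacetalisation should form the second acetonide under conditions too mild to cleave the first one or the MOM ether.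

Step 10
Reactants: 15 bis-acetonide aryl bromide
Product: 17 4-{[(4R,5S)-4-ArB-2,2-dimethyl-1,3-dioxan-5-yl]oxy}-3,5-dimethoxybenzaldehyde (fragment 1), via aryllithium 16 (not isolated)
Conditions: n-BuLi, THF, −78 °C; DMF; aq. NH4Cl
Reagents that add atoms: N,N-dimethylformamide, CN(C)C=O
Why: Bromine–lithium exchange followed by formylation with DMF (Bouveault aldehyde synthesis) should deliver the aldehyde that will become C2 and O1.

Step 11
Reactants: 18 5-iodovanillin
Product: 19 methyl (E)-3-(4-hydroxy-3-iodo-5-methoxyphenyl)prop-2-enoate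
Conditions: Ph3P=CHCO2Me, PhMe, 90 °C
Reagents that add atoms: methyl (triphenylphosphoranylidene)acetate, COC(=O)C=P(c1ccccc1)(c1ccccc1)c1ccccc1
Why: Wittig olefination with a stabilised ylide should give the (E)-cinnamate and tolerates the free phenol.

Step 12
Reactants: 19 iodoferulate
Product: 20 methyl (E)-3-{3-iodo-5-methoxy-4-[(trifluoromethylsulfonyl)oxy]phenyl}prop-2-enoate
Conditions: Tf2O, pyridine, CH2Cl2, 0 °C
Reagents that add atoms: trifluoromethanesulfonic anhydride, O=S(=O)(OS(=O)(=O)C(F)(F)F)C(F)(F)F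
Why: O-sulfonylation of the phenol should give the aryl triflate that later serves as the electrophile at C7a.

Step 13
Reactants: 20 iodo triflate
Product: 21 methyl (E)-3-{3-(2-tert-butoxy-2-oxoethyl)-5-methoxy-4-[(trifluoromethylsulfonyl)oxy]phenyl}prop-2-enoate
Conditions: BrZnCH2CO2t-Bu, Pd(dba)2 (2 mol%), Q-Phos (2 mol%), THF, rt
Reagents that add atoms: (2-tert-butoxy-2-oxoethyl)zinc bromide, CC(C)(C)OC(=O)C[Zn]Br
Why: In this Negishi-type coupling of a Reformatsky reagent (ester α-arylation) zerovalent palladium with a bulky monophosphine should insert into C–I much faster than into C–OTf, so the triflate is kept.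

Step 14
Reactants: 21 tert-butyl ester
Product: 22 {3-methoxy-5-[(E)-3-methoxy-3-oxoprop-1-enyl]-2-[(trifluoromethylsulfonyl)oxy]phenyl}acetic acid
Conditions: CF3CO2H, CH2Cl2, rt
Reagents that add atoms: none
Why: Acidolysis of the tert-butyl ester (E1 loss of isobutene) should leave the methyl ester and the aryl triflate intact.

Step 15
Reactants: 22 arylacetic acid; 23 (4R)-4-benzyl-1,3-oxazolidin-2-one
Product: 25 methyl (E)-3-{3-[2-((4R)-4-benzyl-2-oxo-1,3-oxazolidin-3-yl)-2-oxoethyl]-5-methoxy-4-[(trifluoromethylsulfonyl)oxy]phenyl}prop-2-enoate (fragment 2), via mixed pivalic anhydride 24 (not isolated)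
Conditions: t-BuCOCl, Et3N, THF, −20 °C; then 23, LiCl, rt
Reagents that add atoms: none
Why: Mixed-anhydride activation followed by LiCl-assisted N-acylation of the oxazolidinone should give the imide without a strong base that could attack the triflate.

Step 16
Reactants: 17 aldehyde (fragment 1); 25 imide (fragment 2)
Product: 28 (4R)-4-benzyl-3-({(2R,3R)-2-ArC-7-methoxy-5-[(E)-3-methoxy-3-oxoprop-1-enyl]-2,3-dihydro-1-benzofuran-3-yl}carbonyl)-1,3-oxazolidin-2-one (2,3-trans), via boron enolate 26 (not isolated), via boron aldolate 27 (not isolated)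
Conditions: n-Bu2BOTf, i-Pr2NEt, PhMe, 0 °C; 17, −78 → 0 °C; then Cs2CO3, Pd2(dba)3 (5 mol%), RockPhos (12 mol%), 60 °C
Reagents that add atoms: none
Why: Proposed new method: n-Bu2BOTf/i-Pr2NEt should turn 25 into the (Z)-boron enolate 26, which adds to 17 through a closed Zimmerman–Traxler chair (Evans syn-aldol) to give borinate 27 and the C2–C3 bond, after which Cs2CO3 converts the O–B bond into a borate that hands the alkoxide to the arylpalladium triflate formed by oxidative addition of zerovalent palladium into C7a–OTf, and C–O reductive elimination gives the O1–C7a bond. The closest known reaction types are the Evans boron aldol of N-arylacetyl oxazolidinones and the Buchwald–Hartwig intramolecular etherification of secondary alcohols with aryl halides and triflates (alkoxide delivery from boron has an analogue in palladium-catalysed methoxylation with borate salts), and what is new is their union in one flask on a boron aldolate. Ring E (O1, C2, C3, C3a, C7a) closes as a five-membered ring by reductive elimination from a six-membered oxapalladacycle, so the step is a formal [3+2] annulation of the C=O of 17 with the C3–C3a–C7a unit of 25. C2 and C3 are set together in the aldol: the (R)-benzyl group of the auxiliary shields one face of the enolate and the chair with the aryl group of 17 equatorial gives the syn (2R,3R) adduct, which maps directly onto the 2,3-trans ring, while the C–O coupling leaves C2 untouched and C3, still epimerisable next to the imide, can only drift towards the more stable trans isomer. The step needs C–O reductive elimination to be faster than β-hydride elimination or retro-aldol cleavage of the alkoxide, which the bulky biaryl phosphine and the weak, poorly soluble base are chosen to secure, and it needs O-arylation to beat enolate C-arylation, which the five-membered ring closure secures because intramolecular C-arylation would need a three-membered ring.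

Step 17
Reactants: 28 dihydrobenzofuran imide
Product: 29 methyl (E)-3-[(2R,3S)-2-ArC-3-(hydroxymethyl)-7-methoxy-2,3-dihydro-1-benzofuran-5-yl]prop-2-enoate
Conditions: LiBH4, H2O (1 equiv), THF, 0 °C
Reagents that add atoms: none
Why: Hydride cleavage of the imide (reductive removal of the oxazolidinone auxiliary) should be faster than reduction of the conjugated methyl ester at 0 °C and turns the C3 acyl group into the hydroxymethyl group without touching C2 or C3.

Step 18
Reactants: 29 hydroxy ester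
Product: 30 (E)-3-[(2R,3S)-2-ArC-3-(hydroxymethyl)-7-methoxy-2,3-dihydro-1-benzofuran-5-yl]prop-2-en-1-ol
Conditions: i-Bu2AlH, CH2Cl2, −78 °C; aq. KNaC4H4O6
Reagents that add atoms: none
Why: i-Bu2AlH should reduce the cinnamate by 1,2-hydride addition to the allylic alcohol at −78 °C, where the acetonides and the MOM ether are inert.

Step 19
Reactants: 30 diol
Product: 31 (E)-3-[(2R,3S)-2-ArC-3-(hydroxymethyl)-7-methoxy-2,3-dihydro-1-benzofuran-5-yl]prop-2-enal
Conditions: MnO2, CH2Cl2, rt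
Reagents that add atoms: none
Why: MnO2 should oxidise only the allylic (cinnamyl) alcohol, since the saturated primary alcohol at C3 is unreactive and the benzylic carbinols are locked in the acetonides.

Step 20
Reactants: 31 protected enal
Product: 32 CNP0192639.1 (target)
Conditions: 2 M aq. HCl, THF, rt
Reagents that add atoms: none
Why: Acid-catalysed acetal hydrolysis should cleave both acetonides and the MOM ether in one operation while the enal and the thermodynamically favoured trans ring E persist.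

Compound list
1 | vanillin (4-hydroxy-3-methoxybenzaldehyde) | COc1cc(C=O)ccc1O | starting material
2 | 3-methoxy-4-(methoxymethoxy)benzaldehyde | COCOc1ccc(C=O)cc1OC | intermediate
3 | 4-bromo-2,6-dimethoxyphenol | COc1cc(Br)cc(OC)c1O | starting material
4 | (4S)-4-benzyl-3-(chloroacetyl)-1,3-oxazolidin-2-one | ClCC(=O)N1[C@@H](Cc2ccccc2)COC1=O | starting material
5 | (4S)-4-benzyl-3-[(4-bromo-2,6-dimethoxyphenoxy)acetyl]-1,3-oxazolidin-2-one | COc1cc(Br)cc(OC)c1OCC(=O)N1[C@@H](Cc2ccccc2)COC1=O | intermediate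
6 | (4S)-4-benzyl-3-{(2R,3R)-2-(4-bromo-2,6-dimethoxyphenoxy)-3-[3-methoxy-4-(methoxymethoxy)phenyl]-3-(trimethylsilyloxy)propanoyl}-1,3-oxazolidin-2-one | COCOc1ccc(cc1OC)[C@@H](O[Si](C)(C)C)[C@H](C(=O)N1[C@@H](Cc2ccccc2)COC1=O)Oc1c(OC)cc(Br)cc1OC | intermediate
7 | (2S,3R)-2-(4-bromo-2,6-dimethoxyphenoxy)-3-[3-methoxy-4-(methoxymethoxy)phenyl]-3-(trimethylsilyloxy)propan-1-ol (not isolated) | COCOc1ccc(cc1OC)[C@@H](O[Si](C)(C)C)[C@H](CO)Oc1c(OC)cc(Br)cc1OC | intermediate
8 | (1R,2S)-2-(4-bromo-2,6-dimethoxyphenoxy)-1-[3-methoxy-4-(methoxymethoxy)phenyl]propane-1,3-diol (erythro) | COCOc1ccc(cc1OC)[C@@H](O)[C@H](CO)Oc1c(OC)cc(Br)cc1OC | intermediate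
9 | (4R,5S)-5-(4-bromo-2,6-dimethoxyphenoxy)-4-[3-methoxy-4-(methoxymethoxy)phenyl]-2,2-dimethyl-1,3-dioxane | COCOc1ccc(cc1OC)[C@H]1OC(C)(C)OC[C@@H]1Oc1c(OC)cc(Br)cc1OC | intermediate
10 | aryllithium from 9, Li in place of Br (not isolated) | COCOc1ccc(cc1OC)[C@H]1OC(C)(C)OC[C@@H]1Oc1c(OC)cc([Li])cc1OC | intermediate
11 | 3,5-dimethoxy-4-({(4R,5S)-4-[3-methoxy-4-(methoxymethoxy)phenyl]-2,2-dimethyl-1,3-dioxan-5-yl}oxy)benzaldehyde | COCOc1ccc(cc1OC)[C@H]1OC(C)(C)OC[C@@H]1Oc1c(OC)cc(C=O)cc1OC | intermediate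
12 | (4S)-4-benzyl-3-[(2R,3R)-3-ArB-2-(4-bromo-2,6-dimethoxyphenoxy)-3-(trimethylsilyloxy)propanoyl]-1,3-oxazolidin-2-one | COCOc1ccc(cc1OC)[C@H]1OC(C)(C)OC[C@@H]1Oc1c(OC)cc(cc1OC)[C@@H](O[Si](C)(C)C)[C@H](C(=O)N1[C@@H](Cc2ccccc2)COC1=O)Oc1c(OC)cc(Br)cc1OC | intermediate
13 | (2S,3R)-3-ArB-2-(4-bromo-2,6-dimethoxyphenoxy)-3-(trimethylsilyloxy)propan-1-ol (not isolated) | COCOc1ccc(cc1OC)[C@H]1OC(C)(C)OC[C@@H]1Oc1c(OC)cc(cc1OC)[C@@H](O[Si](C)(C)C)[C@H](CO)Oc1c(OC)cc(Br)cc1OC | intermediate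
14 | (1R,2S)-1-ArB-2-(4-bromo-2,6-dimethoxyphenoxy)propane-1,3-diol (erythro) | COCOc1ccc(cc1OC)[C@H]1OC(C)(C)OC[C@@H]1Oc1c(OC)cc(cc1OC)[C@@H](O)[C@H](CO)Oc1c(OC)cc(Br)cc1OC | intermediate
15 | (4R,5S)-4-ArB-5-(4-bromo-2,6-dimethoxyphenoxy)-2,2-dimethyl-1,3-dioxane | COCOc1ccc(cc1OC)[C@H]1OC(C)(C)OC[C@@H]1Oc1c(OC)cc(cc1OC)[C@H]1OC(C)(C)OC[C@@H]1Oc1c(OC)cc(Br)cc1OC | intermediate
16 | aryllithium from 15, Li in place of Br (not isolated) | COCOc1ccc(cc1OC)[C@H]1OC(C)(C)OC[C@@H]1Oc1c(OC)cc(cc1OC)[C@H]1OC(C)(C)OC[C@@H]1Oc1c(OC)cc([Li])cc1OC | intermediate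
17 | 4-{[(4R,5S)-4-ArB-2,2-dimethyl-1,3-dioxan-5-yl]oxy}-3,5-dimethoxybenzaldehyde (fragment 1) | COCOc1ccc(cc1OC)[C@H]1OC(C)(C)OC[C@@H]1Oc1c(OC)cc(cc1OC)[C@H]1OC(C)(C)OC[C@@H]1Oc1c(OC)cc(C=O)cc1OC | intermediate
18 | 5-iodovanillin (4-hydroxy-3-iodo-5-methoxybenzaldehyde) | COc1cc(C=O)cc(I)c1O | starting material
19 | methyl (E)-3-(4-hydroxy-3-iodo-5-methoxyphenyl)prop-2-enoate | COC(=O)/C=C/c1cc(I)c(O)c(OC)c1 | intermediate
20 | methyl (E)-3-{3-iodo-5-methoxy-4-[(trifluoromethylsulfonyl)oxy]phenyl}prop-2-enoate | COC(=O)/C=C/c1cc(I)c(OS(=O)(=O)C(F)(F)F)c(OC)c1 | intermediate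
21 | methyl (E)-3-{3-(2-tert-butoxy-2-oxoethyl)-5-methoxy-4-[(trifluoromethylsulfonyl)oxy]phenyl}prop-2-enoate | COC(=O)/C=C/c1cc(CC(=O)OC(C)(C)C)c(OS(=O)(=O)C(F)(F)F)c(OC)c1 | intermediate
22 | {3-methoxy-5-[(E)-3-methoxy-3-oxoprop-1-enyl]-2-[(trifluoromethylsulfonyl)oxy]phenyl}acetic acid | COC(=O)/C=C/c1cc(CC(=O)O)c(OS(=O)(=O)C(F)(F)F)c(OC)c1 | intermediate
23 | (4R)-4-benzyl-1,3-oxazolidin-2-one | O=C1N[C@H](Cc2ccccc2)CO1 | starting material
24 | mixed anhydride of 22 and pivalic acid (not isolated) | COC(=O)/C=C/c1cc(CC(=O)OC(=O)C(C)(C)C)c(OS(=O)(=O)C(F)(F)F)c(OC)c1 | intermediate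
25 | methyl (E)-3-{3-[2-((4R)-4-benzyl-2-oxo-1,3-oxazolidin-3-yl)-2-oxoethyl]-5-methoxy-4-[(trifluoromethylsulfonyl)oxy]phenyl}prop-2-enoate (fragment 2) | COC(=O)/C=C/c1cc(CC(=O)N2[C@H](Cc3ccccc3)COC2=O)c(OS(=O)(=O)C(F)(F)F)c(OC)c1 | intermediate
26 | (Z)-dibutylboron enolate of 25 (not isolated) | COC(=O)/C=C/c1cc(/C=C(\OB(CCCC)CCCC)N2[C@H](Cc3ccccc3)COC2=O)c(OS(=O)(=O)C(F)(F)F)c(OC)c1 | intermediate
27 | dibutylboron aldolate, the (2R,3R) syn adduct of 26 and 17, O-BBu2 on the carbinol carbon (not isolated) | COCOc1ccc(cc1OC)[C@H]1OC(C)(C)OC[C@@H]1Oc1c(OC)cc(cc1OC)[C@H]1OC(C)(C)OC[C@@H]1Oc1c(OC)cc(cc1OC)[C@H](OB(CCCC)CCCC)[C@@H](c1cc(/C=C/C(=O)OC)cc(OC)c1OS(=O)(=O)C(F)(F)F)C(=O)N1[C@H](Cc2ccccc2)COC1=O | intermediate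
28 | (4R)-4-benzyl-3-({(2R,3R)-2-ArC-7-methoxy-5-[(E)-3-methoxy-3-oxoprop-1-enyl]-2,3-dihydro-1-benzofuran-3-yl}carbonyl)-1,3-oxazolidin-2-one (2,3-trans) | COCOc1ccc(cc1OC)[C@H]1OC(C)(C)OC[C@@H]1Oc1c(OC)cc(cc1OC)[C@H]1OC(C)(C)OC[C@@H]1Oc1c(OC)cc(cc1OC)[C@@H]1Oc2c(OC)cc(/C=C/C(=O)OC)cc2[C@H]1C(=O)N1[C@H](Cc2ccccc2)COC1=O | intermediate
29 | methyl (E)-3-[(2R,3S)-2-ArC-3-(hydroxymethyl)-7-methoxy-2,3-dihydro-1-benzofuran-5-yl]prop-2-enoate | COCOc1ccc(cc1OC)[C@H]1OC(C)(C)OC[C@@H]1Oc1c(OC)cc(cc1OC)[C@H]1OC(C)(C)OC[C@@H]1Oc1c(OC)cc(cc1OC)[C@@H]1Oc2c(OC)cc(/C=C/C(=O)OC)cc2[C@H]1CO | intermediate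
30 | (E)-3-[(2R,3S)-2-ArC-3-(hydroxymethyl)-7-methoxy-2,3-dihydro-1-benzofuran-5-yl]prop-2-en-1-ol | COCOc1ccc(cc1OC)[C@H]1OC(C)(C)OC[C@@H]1Oc1c(OC)cc(cc1OC)[C@H]1OC(C)(C)OC[C@@H]1Oc1c(OC)cc(cc1OC)[C@@H]1Oc2c(OC)cc(/C=C/CO)cc2[C@H]1CO | intermediate
31 | (E)-3-[(2R,3S)-2-ArC-3-(hydroxymethyl)-7-methoxy-2,3-dihydro-1-benzofuran-5-yl]prop-2-enal | COCOc1ccc(cc1OC)[C@H]1OC(C)(C)OC[C@@H]1Oc1c(OC)cc(cc1OC)[C@H]1OC(C)(C)OC[C@@H]1Oc1c(OC)cc(cc1OC)[C@@H]1Oc2c(OC)cc(/C=C/C=O)cc2[C@H]1CO | intermediate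
32 | CNP0192639.1 | COc1cc([C@@H](O)[C@H](CO)Oc2c(OC)cc([C@@H](O)[C@H](CO)Oc3c(OC)cc([C@@H]4Oc5c(OC)cc(/C=C/C=O)cc5[C@H]4CO)cc3OC)cc2OC)ccc1O | target

Total step count: 20. Longest linear sequence: 14 steps (steps 1, 3–10 and 16–20, from vanillin).

Steps most likely to fail

1. Step 16 (proposed new method). The aldolate may lose its C2 configuration by retro-aldol cleavage before ring closure, the palladium alkoxide may undergo β-hydride elimination, or the alkoxide may not transfer from boron to palladium. The fallback uses known chemistry, sets out from 17 (with 25) and comes back to the route at 29. The Evans boron syn-aldol of 25 with 17 (n-Bu2BOTf, i-Pr2NEt, then H2O2/pH 7 buffer work-up) should give the free syn-aldol imide F1. LiBH4 then removes the auxiliary to give the 1,3-diol F2, and TBSCl/imidazole silylates only the primary hydroxyl to give the silyl ether F3. Buchwald–Hartwig intramolecular O-arylation of the secondary benzylic alcohol with the aryl triflate (Pd2(dba)3, RockPhos, Cs2CO3, PhMe, 80 °C), now without any retro-aldol path, closes ring E to the trans-dihydrobenzofuran silyl ether F4. Bu4NF then gives 29.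

2. Step 3 (and its repeat in step 7). Silyl turnover may stall, or the aryloxy-substituted enolate may react with poor anti selectivity or facial control. The fallback sets out from 2 and comes back at 8. Alkylation of 3 with (4R)-4-benzyl-3-(chloroacetyl)-1,3-oxazolidin-2-one gives the enantiomeric glycolate imide F5. Its Evans boron syn-aldol with 2 (n-Bu2BOTf, i-Pr2NEt) gives the syn (2R,3S) adduct F6. Mitsunobu inversion at the benzylic carbinol (4-nitrobenzoic acid, PPh3, DIAD) gives the anti 4-nitrobenzoate F7. Excess LiBH4 then cleaves both the auxiliary and the benzoate to give 8.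

3. Step 17. Hydride may attack the ring carbonyl of the hindered imide (opening the auxiliary), C3 may epimerise, or the cinnamate may be reduced as well. The fallback sets out from 28 and comes back at 29. LiOH/H2O2 hydrolysis of the imide gives the carboxylic acid F8, and BH3·THF reduces the acid chemoselectively beside the methyl ester to give 29.

Further compounds
F1 | step 16 | (4R)-4-benzyl-3-[(2R,3R)-3-ArC-3-hydroxy-2-{3-methoxy-5-[(E)-3-methoxy-3-oxoprop-1-enyl]-2-[(trifluoromethylsulfonyl)oxy]phenyl}propanoyl]-1,3-oxazolidin-2-one | COCOc1ccc(cc1OC)[C@H]1OC(C)(C)OC[C@@H]1Oc1c(OC)cc(cc1OC)[C@H]1OC(C)(C)OC[C@@H]1Oc1c(OC)cc(cc1OC)[C@H](O)[C@@H](c1cc(/C=C/C(=O)OC)cc(OC)c1OS(=O)(=O)C(F)(F)F)C(=O)N1[C@H](Cc2ccccc2)COC1=O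
F2 | step 16 | methyl (E)-3-{3-[(1S,2R)-2-ArC-1,3-dihydroxypropan-... as drawn: (1R,2S)-1-ArC-2-aryl-propane-1,3-diol, aryl = 3-methoxy-5-[(E)-3-methoxy-3-oxoprop-1-enyl]-2-[(trifluoromethylsulfonyl)oxy]phenyl | COCOc1ccc(cc1OC)[C@H]1OC(C)(C)OC[C@@H]1Oc1c(OC)cc(cc1OC)[C@H]1OC(C)(C)OC[C@@H]1Oc1c(OC)cc(cc1OC)[C@H](O)[C@@H](c1cc(/C=C/C(=O)OC)cc(OC)c1OS(=O)(=O)C(F)(F)F)CO
F3 | step 16 | 3-O-(tert-butyldimethylsilyl) ether of F2 (primary hydroxyl silylated) | COCOc1ccc(cc1OC)[C@H]1OC(C)(C)OC[C@@H]1Oc1c(OC)cc(cc1OC)[C@H]1OC(C)(C)OC[C@@H]1Oc1c(OC)cc(cc1OC)[C@H](O)[C@@H](c1cc(/C=C/C(=O)OC)cc(OC)c1OS(=O)(=O)C(F)(F)F)CO[Si](C)(C)C(C)(C)C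
F4 | step 16 | methyl (E)-3-[(2R,3S)-2-ArC-3-{[(tert-butyldimethylsilyl)oxy]methyl}-7-methoxy-2,3-dihydro-1-benzofuran-5-yl]prop-2-enoate | COCOc1ccc(cc1OC)[C@H]1OC(C)(C)OC[C@@H]1Oc1c(OC)cc(cc1OC)[C@H]1OC(C)(C)OC[C@@H]1Oc1c(OC)cc(cc1OC)[C@@H]1Oc2c(OC)cc(/C=C/C(=O)OC)cc2[C@H]1CO[Si](C)(C)C(C)(C)C
F5 | step 3 | (4R)-4-benzyl-3-[(4-bromo-2,6-dimethoxyphenoxy)acetyl]-1,3-oxazolidin-2-one | COc1cc(Br)cc(OC)c1OCC(=O)N1[C@H](Cc2ccccc2)COC1=O
F6 | step 3 | (4R)-4-benzyl-3-{(2R,3S)-2-(4-bromo-2,6-dimethoxyphenoxy)-3-hydroxy-3-[3-methoxy-4-(methoxymethoxy)phenyl]propanoyl}-1,3-oxazolidin-2-one | COCOc1ccc(cc1OC)[C@H](O)[C@H](C(=O)N1[C@H](Cc2ccccc2)COC1=O)Oc1c(OC)cc(Br)cc1OC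
F7 | step 3 | (1R,2R)-3-[(4R)-4-benzyl-2-oxo-1,3-oxazolidin-3-yl]-2-(4-bromo-2,6-dimethoxyphenoxy)-1-[3-methoxy-4-(methoxymethoxy)phenyl]-3-oxopropyl 4-nitrobenzoate | COCOc1ccc(cc1OC)[C@@H](OC(=O)c1ccc(cc1)[N+](=O)[O-])[C@H](C(=O)N1[C@H](Cc2ccccc2)COC1=O)Oc1c(OC)cc(Br)cc1OC
F8 | step 17 | (2R,3R)-2-ArC-7-methoxy-5-[(E)-3-methoxy-3-oxoprop-1-enyl]-2,3-dihydro-1-benzofuran-3-carboxylic acid | COCOc1ccc(cc1OC)[C@H]1OC(C)(C)OC[C@@H]1Oc1c(OC)cc(cc1OC)[C@H]1OC(C)(C)OC[C@@H]1Oc1c(OC)cc(cc1OC)[C@@H]1Oc2c(OC)cc(/C=C/C(=O)OC)cc2[C@H]1C(=O)O
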